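**Assumptions.** The target has no stereocentres, so it is achiral and "single enantiomer" has no content. 4-Methoxy-3,5-dimethylphenol (1) is taken to be commercially available (Dakin oxidation of 4-methoxy-3,5-dimethylbenzaldehyde makes it in one step).

## Retrosynthesis
- The target is a primary benzylic acetate and a 2-hydroxybenzophenone whose phenol is masked as a MOM ether. It comes from the hydroxy-ketone by acetylation, then MOM removal.
- The diaryl ketone C–C bond is cut back to 2,6-dimethoxyphenyllithium plus a 7-MOMO-phthalide. The lactone masks the CH2OH and activates the carbonyl.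
- The phthalide comes from carboxylate-directed lateral oxygenation of the ortho-methyl group of a benzoic acid, which closes the only ring formed in the synthesis. That acid comes from directed ortho-lithiation and carboxylation of the MOM ether of the symmetric phenol 1.
- Because phenol 1 is symmetric, the two ortho positions are equivalent, so there is no regiochemistry problem for the carboxylation. The carboxylate then distinguishes the two methyl groups.

## Forward route

**Step 1**
Reactants: 1 (4-methoxy-3,5-dimethylphenol); 2 (chloromethyl methyl ether, MOMCl)
Product: 3 (2-methoxy-1,3-dimethyl-5-(methoxymethoxy)benzene)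
Conditions: MOMCl, i-Pr2NEt, CH2Cl2, 0 °C → rt
Reagents that add atoms: MOMCl, ClCOC
Why: Williamson-type O-alkylation protects the phenol and installs a strong ortho-directing group for the next step. No stereocentre is formed.

**Step 2**
Reactants: 3; 4 (CO2)
Product: 5 (5-methoxy-2-(methoxymethoxy)-4,6-dimethylbenzoic acid)
Conditions: n-BuLi, THF, 0 °C → rt; then solid CO2, −78 °C → rt; 1 M citric acid workup
Reagents that add atoms: carbon dioxide, O=C=O
Why: Directed ortho-metalation occurs next to OMOM. The two ring C–H positions ortho to OMOM are equivalent (each sits between OMOM and a methyl), so a single regioisomer results. Carboxylation then gives the benzoic acid.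

**Step 3**
Reactants: 5; 6 (Davis oxaziridine, 2-(phenylsulfonyl)-3-phenyloxaziridine)
Product: 7 (4-methoxy-7-(methoxymethoxy)-5-methylisobenzofuran-1(3H)-one)
Conditions: LDA (2.6 equiv), THF, −78 → 0 °C; then 6, −78 °C; then 1 M citric acid, rt
Reagents that add atoms: Davis oxaziridine, O=S(=O)(c1ccccc1)N1OC1c1ccccc1 (supplies the O atom)
Why: The carboxylate-directed lateral lithiation (Creger-type dianion) occurs selectively at the ortho methyl, not the para one. The benzylic anion is hydroxylated by electrophilic oxygen transfer, and the 2-(hydroxymethyl)benzoic acid lactonizes on acidification. No stereocentre is formed.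

**Step 4**
Reactants: 7; 8 (1,3-dimethoxybenzene)
Product: 9 ((2,6-dimethoxyphenyl)[2-(hydroxymethyl)-3-methoxy-4-methyl-6-(methoxymethoxy)phenyl]methanone)
Conditions: 8 + n-BuLi, THF, 0 °C (gives 2,6-dimethoxyphenyllithium in situ); add 7, THF, −78 → 0 °C; aq. NH4Cl
Reagents that add atoms: 1,3-dimethoxybenzene, COc1cccc(OC)c1 (as its C2-lithio derivative)
Why: Lateral-selective C2 lithiation of 1,3-dimethoxybenzene, then nucleophilic acyl substitution on the lactone. The stable lithium lactolate prevents double addition, and collapse on work-up gives the open hydroxy-ketone. The crowded diaryl ketone should stay open-chain rather than close to a lactol. No stereocentre is formed.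

**Step 5**
Reactants: 9; 10 (acetic anhydride)
Product: 11 (the benzylic acetate of 9)
Conditions: Ac2O, Et3N, cat. DMAP, CH2Cl2, rt
Reagents that add atoms: acetic anhydride, CC(=O)OC(C)=O
Why: Chemoselective O-acetylation of the only free hydroxyl group (the primary benzylic alcohol). The MOM-protected phenol and the ketone are untouched.

**Step 6**
Reactants: 11
Product: 12 (Preacredinone A)
Conditions: TFA, CH2Cl2 (1:4), 0 °C → rt
Reagents that add atoms: none
Why: Acid-catalysed acetal cleavage removes the aryl MOM ether. The benzylic acetate and the methyl ethers are stable, and the liberated phenol is hydrogen-bonded to the ketone. The product is achiral.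

## Compound list
1 | 4-methoxy-3,5-dimethylphenol | Oc1cc(C)c(OC)c(C)c1 | starting material
2 | chloromethyl methyl ether (MOMCl) | ClCOC | starting material (reagent)
3 | 2-methoxy-1,3-dimethyl-5-(methoxymethoxy)benzene | COCOc1cc(C)c(OC)c(C)c1 | intermediate
4 | carbon dioxide | O=C=O | starting material (reagent)
5 | 5-methoxy-2-(methoxymethoxy)-4,6-dimethylbenzoic acid | COCOc1cc(C)c(OC)c(C)c1C(=O)O | intermediate
6 | 2-(phenylsulfonyl)-3-phenyloxaziridine | O=S(=O)(c1ccccc1)N1OC1c1ccccc1 | starting material (reagent)
7 | 4-methoxy-7-(methoxymethoxy)-5-methylisobenzofuran-1(3H)-one | COCOc1cc(C)c(OC)c2COC(=O)c12 | intermediate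
8 | 1,3-dimethoxybenzene | COc1cccc(OC)c1 | starting material
9 | (2,6-dimethoxyphenyl)[2-(hydroxymethyl)-3-methoxy-4-methyl-6-(methoxymethoxy)phenyl]methanone | COCOc1cc(C)c(OC)c(CO)c1C(=O)c1c(OC)cccc1OC | intermediate
10 | acetic anhydride | CC(=O)OC(C)=O | starting material (reagent)
11 | [2-(2,6-dimethoxybenzoyl)-6-methoxy-5-methyl-3-... acetate: 2-(2,6-dimethoxybenzoyl)-3-(methoxymethoxy)-6-methyl-... benzyl acetate, i.e. the acetate of 9 | COCOc1cc(C)c(OC)c(COC(C)=O)c1C(=O)c1c(OC)cccc1OC | intermediate
12 | Preacredinone A | COc1cccc(OC)c1C(=O)c1c(O)cc(C)c(OC)c1COC(C)=O | target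

## Totals
- Total steps: 6.
- Longest linear sequence: 6 steps from 1.

**Three steps most likely to fail**
1. **Step 3 (lateral oxygenation).** The risks are para-methyl or ring lithiation and poor oxygen-transfer yield.
   Fallback: use a different approach, carboxylate-directed Pd(II)-catalysed benzylic C(sp3)–H lactonisation of 5 (Pd(OAc)2 with a stoichiometric oxidant).
2. **Step 4 (hindered ArLi plus hindered lactone).** The risks are low conversion, over-addition, or a lactol product.
   Fallback: open 7 with AlMe3·HN(OMe)Me to the Weinreb amide, silylate the CH2OH, add the aryllithium, then remove the silyl group and acetylate. The stable Weinreb tetrahedral intermediate avoids double addition.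
3. **Step 2 (ortho-lithiation and carboxylation).** The risk is competing lateral lithiation of the methyl groups.
   Fallback: use a different approach. Brominate the phenol 1 ortho to OH (NBS), protect it as the MOM ether, then do Br/Li exchange and CO2 quench to give the same acid 5.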